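**Numbering used throughout.** Each cyclohepta[b]pyran is numbered O1, C2, C3, C4, C4a, C5–C9, C9a. Primed locants belong to the half without the 3-methyl group. Ca–Cd are the diene carbons from C2 to C2′.

## Analysis of the target

The target is built from two tropolone-fused 3,4-dihydro-2H-pyrans (8-hydroxy-7-oxo, 5-methyl) joined through C2 and C2′ by an (E,E)-buta-1,3-diene. It has three stereocentres: C2 (R) and C3 (R), trans to each other on one pyran, and C2′ (R) on the other. The two ether carbons have the same spatial sense, but four sp2 carbons separate them, so neither can control the other, and the single methyl on C3 removes all symmetry. The tropolones are acidic, chelating and tautomeric, so any O-derivative can exist as two regioisomers. The most fragile bonds are C2–O1 and C2′–O1′: they are allylic (dienylic in the target) and their oxygen is a vinylogous carboxylate, so acid, zerovalent palladium or a carbanion on Ca or Cd can break them. The difficulties are the 1,2,4-trioxygenated, methyl-bearing seven-membered aromatic ring, the regioselective fusion of a pyran to C4a/C9a, the trans C2/C3 pair, the isolated C2′ centre, and a late union that leaves the ether carbons untouched. The strategy rests on one feature: if the oxygens on C7 and C8 are tied together, O1 and C9a are the oxygen and carbon of a tropone carbonyl and C4a is the carbon next to it. C2–C3–C4, with vinyl on C2, methyl on C3 and room for two esters on C4, is then the opened form of a 2-methyl-3-vinylcyclopropane-1,1-diester. That three-carbon unit can be added across the carbonyl oxygen and the alpha-carbon of a tropone, and the aromaticity is restored by removing hydride from C4a.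

## Retrosynthetic reasoning

**39 to 38.** The two O–CH3 bonds are cut last. Free tropolones chelate every metal used in the end-game, so they are carried as methyl ethers, and either ether regioisomer returns the same tropolone. The forward step must cleave the methyl groups without ionising the dienylic ether bonds.

**38 to 26 and 37.** The Cb–Cc single bond is cut. Each half then keeps the two alkene carbons that its vinyl group already supplies, and the bond is made between two sp2 carbons of fixed E geometry. A carbonyl olefination at Ca=Cb or Cc=Cd was not used: it needs a carbanion on, or allylic to, a carbon next to O1 or O1′, and that vinylogous carboxylate oxygen would be expelled. The forward coupling must retain both alkene geometries.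

**26 to 23, and 37 to 36.** The alkenyl iodide comes from the vinyl group by cleavage to the aldehyde 25 and one-carbon iodo-olefination. The alkenylboronate comes from the vinyl group by cross-metathesis. The aldehyde is placed on the half that has C3, because there a loss of configuration at C2 would give a separable diastereomer and not a hidden enantiomer.

**23 to 18, and 36 to 31.** The two C4–CO2Me bonds are cut. The esters are the price of the annulation and go in two stages, one by dealkoxycarbonylation and one by radical decarboxylation of the acid (21, 34). The tropolone is methylated in between (20, 33), so that the carboxyl group can be activated. Both removals are placed after re-aromatisation, because a cycloheptatriene C–H bond would survive neither the heat nor the thiyl radicals.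

**18 to 16, and 31 to 29.** The C4a–H bond and the ketal on O7/O8 are restored. This puts the seven-membered ring at the cycloheptatriene level, which is what the annulation delivers. The forward step must take hydride from C4a and release the ketal carbon without opening the pyran.

**16 to 10 and 14, and 29 to 10 and 27.** O1–C2 and C4–C4a are cut together. This is the only disconnection that removes the pyran ring, both of its ring-forming bonds and the C2 centre in one step. It leaves a tropone that serves both halves and a cyclopropane that already holds C3. The forward reaction must send the malonate carbon to C4a and not to C9, close through oxygen, and give the trans C2/C3 pair (or, for 29, the R centre at C2′ under ligand control).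

**14 to 11 and 12.** The vinyl carbon is removed to the aldehyde 13, and the three ring bonds of 13 are cut to an enal and a bromomalonate. An amine catalyst sets the methyl-bearing centre, and ring closure places the formyl group trans to it.

**10 to 1 and 3.** The ketal is removed to the hydroxytropolone 9, the O-methyl group is put back (8) and bromine is put back on the future C4a (7). The seven-membered ring of 7 is cut to the dibromocyclopropane 4 and further to the Birch diene 2. Ring expansion of an anisole places the methyl group and the three oxygens where the target needs them. The ketal is what forces the third oxygen to be the carbonyl.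

## Alternatives that were turned down

**Alternative 1:** The seven-membered ring is disconnected to a six-membered one: Birch reduction of an anisole, dibromocarbene addition, oxidation to the dione (identical with 6) and base-induced opening of the cyclopropane with loss of bromide give the bromotropolone A1, which is identical with 7. In its favour, every step is of a known type, the substitution pattern of the tropolone is fixed unambiguously, and the bromine sits exactly on the future C4a. On precedent it is stronger than the chosen route, which in fact uses this chemistry to reach 7. As a strategy for the whole molecule it does less: its key step forms no bond of the pyran and no stereocentre. C4–C4a must then be made by an sp2–sp3 coupling at a bromide flanked by a methoxy and a methyl group, O1–C2 by a separate etherification, and C2, C3 and C2′ must come from two separately built chiral chains. The chosen route spends two extra steps on 7 (hydrogenolysis, ketal) and then makes both ring bonds and C2 in one operation from a two-step cyclopropane, with one tropone serving both halves.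

**Alternative 2:** C4a–C9a and C8–C9 are disconnected. A 3-oxidopyrylium, generated from an acetoxypyranone by base and heat, adds across a tethered ethynyl ether and gives the oxygen-bridged bicycle A2, with the carbocycle and the pyran closed at once. In its favour, the tether fixes the regiochemistry, and C2 and C3 are already in the chain, so the key step carries no stereochemical risk at those centres; on that point it is stronger than the chosen key step, which must control C2. Against it, each cyclisation substrate needs a long linear sequence (substituted pyranone, chiral chain, an acid- and heat-sensitive ynol ether), and the two halves need two different substrates with no common intermediate. A2 must still be opened at the oxygen bridge under acid and aromatised, and its C2 substituent is a silyloxymethyl group that has to be turned into a diene terminus. The chosen strategy accepts one unproven step on small molecules and gains convergence on 10 and a vinyl group at C2 from the start.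

**Alternative 3:** O1–C2 and O1′–C2′ are disconnected together. In an open-chain diene-diol that carries both seven-membered rings, the two C9a hydroxyls add in SN2′ fashion under PdCl2(MeCN)2 (divalent palladium), both carbinol hydroxyls leave syn, and the bis(methyl ether) A3, identical with 38, is formed with both pyrans and the E,E-diene. In its favour, it is the most convergent end-game: no union step follows, and the diene geometry and both ether centres come from one chirality transfer. On end-game step economy it is stronger than the chosen route. Against it, the target is not symmetric, so the two arms cannot be attached in a two-directional way and C3 must be set separately. The C9a hydroxyl must be the only free oxygen of each ring, which requires a regioselective differentiation of three ring oxygens. The fidelity of a double 1,3-transfer through two six-membered closures is open, and a failure is found only at the last, most valuable intermediate. The chosen strategy places its risk early, where the material is cheap, and reaches the same compound 38.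

Key step: step 10

## Assumptions

- Step 8: the (R)-configured prolinol silyl ether is taken to give (2S,3S)-13, by the usual model in which the diaryl(silyloxy)methyl group shields one face of the E-iminium ion. If the sense is the reverse, the (S)-catalyst is used.
- Step 18: the (1R,2R)-ligand is taken to give the 2R centre of 29. If not, its enantiomer is used.
- Steps 13 and 21: the tropolone methyl ethers are drawn as the 7-methoxy-8-oxo isomers. The 8-methoxy-7-oxo isomers, if formed, react alike and give the same tropolones in step 26.
- C4a in 16 and 29 and C4 in 19–22 and 32–35 are transient centres. One C4a epimer is drawn, C4 is left open, and all isomers converge.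

## Route

Step 1
Reactants: 1 2-methylanisole
Product: 2 1-methoxy-2-methylcyclohexa-1,4-diene
Conditions: Li, NH3(l), t-BuOH, THF, −78 to −33 °C; MeOH quench
Reagents that add atoms: none
Why: Birch reduction; both donor groups end on the same double bond, so the ring is reduced at the two carbons flanking that bond and the tetrasubstituted enol ether needed for step 2 results.

Step 2
Reactants: 2 1-methoxy-2-methylcyclohexa-1,4-diene; 3 bromoform
Product: 4 7,7-dibromo-1-methoxy-6-methylbicyclo[4.1.0]hept-3-ene (racemic)
Conditions: KOt-Bu, pentane, −10 to 0 °C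
Reagents that add atoms: none
Why: Dihalocarbene cyclopropanation; dibromocarbene from 3 is electrophilic and should add to the electron-rich tetrasubstituted enol ether double bond in preference to the disubstituted one.

Step 3
Reactants: 4 7,7-dibromo-1-methoxy-6-methylbicyclo[4.1.0]hept-3-ene
Product: 5 7,7-dibromo-1-methoxy-6-methylbicyclo[4.1.0]heptane-3,4-diol (racemic cis-diol)
Conditions: OsO4 (cat.), NMO, acetone–H2O, rt
Reagents that add atoms: osmium tetroxide, O=[Os](=O)(=O)=O (catalytic carrier of the two oxygens); N-methylmorpholine N-oxide, C[N+]1([O-])CCOCC1 (stoichiometric oxygen source)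
Why: Upjohn dihydroxylation of the remaining alkene; the configuration of the diol does not matter because both carbinol carbons become sp2.

Step 4
Reactants: 5 7,7-dibromo-1-methoxy-6-methylbicyclo[4.1.0]heptane-3,4-diol
Product: 7 5-bromo-6-methoxy-4-methyltropolone, via the bicyclic 3,4-dione 6 (not isolated)
Conditions: (CF3CO)2O, DMSO, CH2Cl2, −78 °C; then Et3N, −78 °C to rt
Reagents that add atoms: none
Why: Swern-type double oxidation gives 6; triethylamine enolises it, the strained dibromocyclopropane opens with loss of bromide, and tautomerisation gives the aromatic tropolone with bromine on the carbon between the methoxy- and methyl-bearing carbons.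

Step 5
Reactants: 7 5-bromo-6-methoxy-4-methyltropolone
Product: 8 6-methoxy-4-methyltropolone
Conditions: H2 (1 atm), Pd/C, NaOAc, MeOH, rt
Reagents that add atoms: none
Why: Hydrogenolysis of the ring C–Br bond; the tropolone ring is reduced much more slowly and acetate takes up the HBr.

Step 6
Reactants: 8 6-methoxy-4-methyltropolone
Product: 9 6-hydroxy-4-methyltropolone (2,6-dihydroxy-4-methylcyclohepta-2,4,6-trien-1-one, tautomeric)
Conditions: BBr3, CH2Cl2, −78 to 0 °C; then H2O
Reagents that add atoms: none
Why: Lewis-acid ether cleavage; bromide attacks the methyl group of the boron-complexed vinylogous ester in an SN2 step.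

Step 7
Reactants: 9 6-hydroxy-4-methyltropolone
Product: 10 5,6-(isopropylidenedioxy)-3-methyltropone (2,2,7-trimethyl-5H-cyclohepta[d][1,3]dioxol-5-one)
Conditions: 2,2-dimethoxypropane, TsOH (cat.), toluene, reflux over 4 Å sieves
Reagents that add atoms: 2,2-dimethoxypropane, COC(C)(C)OC
Why: Acid-catalysed ketal exchange; only the two vicinal oxygens can be bridged by one carbon, which leaves the third oxygen as the carbonyl and fixes the tropone tautomer that the annulation needs.

Step 8
Reactants: 11 crotonaldehyde; 12 dimethyl bromomalonate
Product: 13 dimethyl (2S,3S)-2-formyl-3-methylcyclopropane-1,1-dicarboxylate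
Conditions: (R)-2-[diphenyl(trimethylsilyloxy)methyl]pyrrolidine (20 mol %), 2,6-lutidine, CH2Cl2, 0 °C to rt
Reagents that add atoms: none
Why: Organocatalytic Michael-initiated ring closure; the bromomalonate adds to the unshielded face of the iminium ion, which sets the methyl-bearing centre, and the enamine then displaces bromide (3-exo-tet) with the formyl group trans to methyl.

Step 9
Reactants: 13 dimethyl (2S,3S)-2-formyl-3-methylcyclopropane-1,1-dicarboxylate
Product: 14 dimethyl (2S,3S)-2-methyl-3-vinylcyclopropane-1,1-dicarboxylate
Conditions: Ph3PCH3Br, KN(SiMe3)2, THF, −78 to 0 °C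
Reagents that add atoms: methyltriphenylphosphonium bromide, C[P+](c1ccccc1)(c1ccccc1)c1ccccc1.[Br-]
Why: Wittig methylenation; the non-stabilised ylide adds to the aldehyde at low temperature faster than it deprotonates the ring, so both centres are kept.

Step 10
Reactants: 10 5,6-(isopropylidenedioxy)-3-methyltropone; 14 dimethyl (2S,3S)-2-methyl-3-vinylcyclopropane-1,1-dicarboxylate
Product: 16 dimethyl (2S,3R,4aR)-2-ethenyl-7,8-(isopropylidenedioxy)-3,5-dimethyl-2,3-dihydrocyclohepta[b]pyran-4,4(4aH)-dicarboxylate, via the allylpalladium malonate zwitterion 15 (not isolated)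
Conditions: Pd2(dba)3·CHCl3 (2.5 mol %), dppe (6 mol %), toluene, degassed, 40 °C
Reagents that add atoms: none
Why: Proposed new method: zerovalent palladium should ionise the strained ring of 14 at its allylic C–C bond with inversion to give 15, whose malonate carbon adds in 1,8-fashion to the carbon next to the carbonyl of 10 (C4–C4a) and whose trienolate oxygen then attacks the internal allyl carbon (O1–C2) and releases the catalyst; the closest known reaction types are the [3+2] cycloadditions of vinylcyclopropane-1,1-diesters with electron-poor alkenes under zerovalent palladium and the Lewis-acid [8+3] cycloadditions of tropones with donor–acceptor cyclopropanes. The dihydropyran closes in a 6-exo mode on the allyl unit, the eight-membered alternative through the allyl terminus being disfavoured. C3 is not touched and keeps the configuration of 14. C2 is set by attack of oxygen anti to palladium, so two inversions amount to retention and the trans ring of 14 becomes the trans C2/C3 pair; if the allyl faces interconvert first, the pseudo-equatorial methyl on C3 in a chair-like closure leads to the same isomer. C4a is a transient centre and either epimer serves. The step needs the malonate to choose C4a over C9, which the dioxole oxygen on C8 should secure by making C9 the electron-rich beta-carbon of an enol ether. It also needs closure through oxygen and not through C9 (the [6+3] mode known for trimethylenemethane–palladium and tropone), which the secondary allyl carbon and the oxygen-flanked C9 should favour. Release of ring strain pays for the loss of tropone conjugation.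

Step 11
Reactants: 16 dimethyl (2S,3R,4aR)-2-ethenyl-7,8-(isopropylidenedioxy)-3,5-dimethyl-2,3-dihydrocyclohepta[b]pyran-4,4(4aH)-dicarboxylate
Product: 18 dimethyl (2S,3R)-2-ethenyl-8-hydroxy-3,5-dimethyl-7-oxo-2,3-dihydrocyclohepta[b]pyran-4,4(7H)-dicarboxylate, via the dioxolotropylium tetrafluoroborate 17 (not isolated)
Conditions: Ph3CBF4, CH2Cl2, 0 °C to rt; then NaOAc/AcOH buffer (pH 4–5), THF–H2O, rt
Reagents that add atoms: none
Why: Hydride abstraction from the sp3 carbon of a cycloheptatriene by the trityl cation should give the aromatic, triply oxygen-stabilised cation 17 from either C4a epimer. In weakly acidic water the ketal carbon ionises, is trapped by water and leaves as acetone, which gives the tropolone; ring carbons are not attacked at this pH, so the allylic ether bond stays closed.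

Step 12
Reactants: 18 dimethyl (2S,3R)-2-ethenyl-8-hydroxy-3,5-dimethyl-7-oxo-2,3-dihydrocyclohepta[b]pyran-4,4(7H)-dicarboxylate
Product: 19 methyl (2S,3R)-2-ethenyl-8-hydroxy-3,5-dimethyl-7-oxo-2,3,4,7-tetrahydrocyclohepta[b]pyran-4-carboxylate (C4 epimers)
Conditions: LiCl, H2O, DMSO, 140 °C
Reagents that add atoms: none
Why: Krapcho dealkoxycarbonylation; chloride removes one methyl group of the geminal diester and the resulting carboxylate loses CO2. The aromatic tropolone tolerates the heat, which the cycloheptatriene 16 would not.

Step 13
Reactants: 19 methyl (2S,3R)-2-ethenyl-8-hydroxy-3,5-dimethyl-7-oxo-2,3,4,7-tetrahydrocyclohepta[b]pyran-4-carboxylate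
Product: 20 methyl (2S,3R)-2-ethenyl-7-methoxy-3,5-dimethyl-8-oxo-2,3,4,8-tetrahydrocyclohepta[b]pyran-4-carboxylate (C4 epimers)
Conditions: MeI, K2CO3, acetone, rt
Reagents that add atoms: iodomethane, CI
Why: Williamson O-alkylation of the tropolonate; the tropolone must be masked before the carboxyl group is activated and before the metal-mediated steps.

Step 14
Reactants: 20 methyl (2S,3R)-2-ethenyl-7-methoxy-3,5-dimethyl-8-oxo-2,3,4,8-tetrahydrocyclohepta[b]pyran-4-carboxylate
Product: 21 (2S,3R)-2-ethenyl-7-methoxy-3,5-dimethyl-8-oxo-2,3,4,8-tetrahydrocyclohepta[b]pyran-4-carboxylic acid (C4 epimers)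
Conditions: LiOH, THF–H2O, 0 °C to rt; then 1 M HCl to pH 3
Reagents that add atoms: lithium hydroxide, [Li+].[OH-]
Why: Saponification; the vinylogous methyl ester of the methoxytropone should be attacked by hydroxide much more slowly than the carboxylic ester at this temperature.

Step 15
Reactants: 21 (2S,3R)-2-ethenyl-7-methoxy-3,5-dimethyl-8-oxo-2,3,4,8-tetrahydrocyclohepta[b]pyran-4-carboxylic acid
Product: 23 (2S,3R)-2-ethenyl-7-methoxy-3,5-dimethyl-3,4-dihydrocyclohepta[b]pyran-8(2H)-one, via the thiohydroxamate ester 22 (not isolated)
Conditions: 1-hydroxypyridine-2(1H)-thione, EDC·HCl, DMAP (cat.), CH2Cl2, 0 °C, dark; then t-BuSH, hν (visible), rt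
Reagents that add atoms: none
Why: Barton reductive decarboxylation; 22 fragments to the C4 radical, which takes hydrogen from the thiol, and the transient C4 centre disappears. No cycloheptatriene C–H bond is left for the thiyl radical to abstract.

Step 16
Reactants: 23 (2S,3R)-2-ethenyl-7-methoxy-3,5-dimethyl-3,4-dihydrocyclohepta[b]pyran-8(2H)-one
Product: 25 (2R,3R)-7-methoxy-3,5-dimethyl-8-oxo-2,3,4,8-tetrahydrocyclohepta[b]pyran-2-carbaldehyde, via the 1,2-diol 24 (not isolated)
Conditions: OsO4 (cat.), NaIO4, 2,6-lutidine, dioxane–H2O, rt
Reagents that add atoms: osmium tetroxide, O=[Os](=O)(=O)=O (catalytic); sodium periodate, [Na+].[O-][I](=O)(=O)=O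
Why: Lemieux–Johnson cleavage; OsO4 should pick the monosubstituted vinyl group over the conjugated, more substituted ring double bonds, and the medium is not basic enough to epimerise C2.

Step 17
Reactants: 25 (2R,3R)-7-methoxy-3,5-dimethyl-8-oxo-2,3,4,8-tetrahydrocyclohepta[b]pyran-2-carbaldehyde
Product: 26 (2R,3R)-2-[(E)-2-iodoethenyl]-7-methoxy-3,5-dimethyl-3,4-dihydrocyclohepta[b]pyran-8(2H)-one
Conditions: CrCl2, CHI3, THF, 0 °C to rt, dark
Reagents that add atoms: iodoform, IC(I)I
Why: Takai olefination; the geminal dichromium species should give the E-alkenyl iodide under non-basic conditions, so the alpha-alkoxy centre C2 is kept.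

Step 18
Reactants: 10 5,6-(isopropylidenedioxy)-3-methyltropone; 27 dimethyl 2-vinylcyclopropane-1,1-dicarboxylate (racemic)
Product: 29 dimethyl (2R,4aR)-2-ethenyl-7,8-(isopropylidenedioxy)-5-methyl-2,3-dihydrocyclohepta[b]pyran-4,4(4aH)-dicarboxylate, via the allylpalladium malonate zwitterion 28 (not isolated)
Conditions: Pd2(dba)3·CHCl3 (2.5 mol %), (1R,2R)-N,N′-bis[2-(diphenylphosphino)benzoyl]cyclohexane-1,2-diamine (7.5 mol %), toluene, degassed, rt
Reagents that add atoms: none
Why: Proposed new method: the same annulation as step 10, but 28 has no stereocentre, its allyl faces interconvert through the unsubstituted terminus, and the chiral bisphosphine should decide which face the trienolate oxygen attacks in the 6-exo closure, which sets C2′; the closest known reaction type is the ligand-controlled dynamic asymmetric [3+2] cycloaddition of racemic 2-vinylcyclopropane-1,1-diesters under zerovalent palladium.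

Step 19
Reactants: 29 dimethyl (2R,4aR)-2-ethenyl-7,8-(isopropylidenedioxy)-5-methyl-2,3-dihydrocyclohepta[b]pyran-4,4(4aH)-dicarboxylate
Product: 31 dimethyl (2R)-2-ethenyl-8-hydroxy-5-methyl-7-oxo-2,3-dihydrocyclohepta[b]pyran-4,4(7H)-dicarboxylate, via the dioxolotropylium tetrafluoroborate 30 (not isolated)
Conditions: Ph3CBF4, CH2Cl2, 0 °C to rt; then NaOAc/AcOH buffer (pH 4–5), THF–H2O, rt
Reagents that add atoms: none
Why: Hydride abstraction and ketal release as in step 11; both C4a′ epimers give the same cation.

Step 20
Reactants: 31 dimethyl (2R)-2-ethenyl-8-hydroxy-5-methyl-7-oxo-2,3-dihydrocyclohepta[b]pyran-4,4(7H)-dicarboxylate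
Product: 32 methyl (2R)-2-ethenyl-8-hydroxy-5-methyl-7-oxo-2,3,4,7-tetrahydrocyclohepta[b]pyran-4-carboxylate (C4 epimers)
Conditions: LiCl, H2O, DMSO, 140 °C
Reagents that add atoms: none
Why: Krapcho dealkoxycarbonylation as in step 12.

Step 21
Reactants: 32 methyl (2R)-2-ethenyl-8-hydroxy-5-methyl-7-oxo-2,3,4,7-tetrahydrocyclohepta[b]pyran-4-carboxylate
Product: 33 methyl (2R)-2-ethenyl-7-methoxy-5-methyl-8-oxo-2,3,4,8-tetrahydrocyclohepta[b]pyran-4-carboxylate (C4 epimers)
Conditions: MeI, K2CO3, acetone, rt
Reagents that add atoms: iodomethane, CI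
Why: Williamson O-alkylation of the tropolonate as in step 13.

Step 22
Reactants: 33 methyl (2R)-2-ethenyl-7-methoxy-5-methyl-8-oxo-2,3,4,8-tetrahydrocyclohepta[b]pyran-4-carboxylate
Product: 34 (2R)-2-ethenyl-7-methoxy-5-methyl-8-oxo-2,3,4,8-tetrahydrocyclohepta[b]pyran-4-carboxylic acid (C4 epimers)
Conditions: LiOH, THF–H2O, 0 °C to rt; then 1 M HCl to pH 3
Reagents that add atoms: lithium hydroxide, [Li+].[OH-]
Why: Saponification as in step 14.

Step 23
Reactants: 34 (2R)-2-ethenyl-7-methoxy-5-methyl-8-oxo-2,3,4,8-tetrahydrocyclohepta[b]pyran-4-carboxylic acid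
Product: 36 (2R)-2-ethenyl-7-methoxy-5-methyl-3,4-dihydrocyclohepta[b]pyran-8(2H)-one, via the thiohydroxamate ester 35 (not isolated)
Conditions: 1-hydroxypyridine-2(1H)-thione, EDC·HCl, DMAP (cat.), CH2Cl2, 0 °C, dark; then t-BuSH, hν (visible), rt
Reagents that add atoms: none
Why: Barton reductive decarboxylation as in step 15; the C4′ centre disappears.

Step 24
Reactants: 36 (2R)-2-ethenyl-7-methoxy-5-methyl-3,4-dihydrocyclohepta[b]pyran-8(2H)-one
Product: 37 (2R)-7-methoxy-5-methyl-2-[(E)-2-(4,4,5,5-tetramethyl-1,3,2-dioxaborolan-2-yl)ethenyl]-3,4-dihydrocyclohepta[b]pyran-8(2H)-one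
Conditions: vinylboronic acid pinacol ester, Hoveyda–Grubbs second-generation catalyst (5 mol %), CH2Cl2, 40 °C
Reagents that add atoms: vinylboronic acid pinacol ester, C=CB1OC(C)(C)C(C)(C)O1
Why: Olefin cross-metathesis; vinylboronates give E-alkenylboronates, the reaction is driven by loss of ethene, and C2′ is not involved.

Step 25
Reactants: 26 (2R,3R)-2-[(E)-2-iodoethenyl]-7-methoxy-3,5-dimethyl-3,4-dihydrocyclohepta[b]pyran-8(2H)-one; 37 (2R)-7-methoxy-5-methyl-2-[(E)-2-(4,4,5,5-tetramethyl-1,3,2-dioxaborolan-2-yl)ethenyl]-3,4-dihydrocyclohepta[b]pyran-8(2H)-one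
Product: 38 (2R,3R)-7-methoxy-2-{(1E,3E)-4-[(2R)-7-methoxy-5-methyl-8-oxo-2,3,4,8-tetrahydrocyclohepta[b]pyran-2-yl]buta-1,3-dien-1-yl}-3,5-dimethyl-3,4-dihydrocyclohepta[b]pyran-8(2H)-one
Conditions: Pd(dppf)Cl2 (5 mol %), K3PO4, THF–H2O, rt
Reagents that add atoms: none
Why: Suzuki–Miyaura coupling; both alkenes react with retention, so the E,E-diene results. Oxidative addition to the alkenyl iodide is fast at room temperature, which should keep the catalyst away from the allylic ether bonds, and no carbanion is formed next to O1 or O1′.

Step 26
Reactants: 38 (2R,3R)-7-methoxy-2-{(1E,3E)-4-[(2R)-7-methoxy-5-methyl-8-oxo-2,3,4,8-tetrahydrocyclohepta[b]pyran-2-yl]buta-1,3-dien-1-yl}-3,5-dimethyl-3,4-dihydrocyclohepta[b]pyran-8(2H)-one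
Product: 39 (2R,3R)-8-hydroxy-2-{(1E,3E)-4-[(2R)-8-hydroxy-5-methyl-7-oxo-2,3,4,7-tetrahydrocyclohepta[b]pyran-2-yl]buta-1,3-dien-1-yl}-3,5-dimethyl-3,4-dihydrocyclohepta[b]pyran-7(2H)-one (CNP0332980.1)
Conditions: MgI2, Et2O–toluene, rt to 50 °C; then cold 0.5 M HCl
Reagents that add atoms: none
Why: Chelation-assisted demethylation; magnesium bridges the tropone carbonyl and the methoxy oxygen and iodide attacks the methyl group (SN2). The secondary dienylic ether carbons are not chelated and are much poorer SN2 centres, and no strong acid or ring-attacking nucleophile is present.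

## Compound list

1 | 2-methylanisole | COc1ccccc1C | starting material
2 | 1-methoxy-2-methylcyclohexa-1,4-diene | COC1=C(C)CC=CC1 | intermediate
3 | bromoform | BrC(Br)Br | starting material
4 | 7,7-dibromo-1-methoxy-6-methylbicyclo[4.1.0]hept-3-ene (racemic) | COC12CC=CCC1(C)C2(Br)Br | intermediate
5 | 7,7-dibromo-1-methoxy-6-methylbicyclo[4.1.0]heptane-3,4-diol (racemic cis-diol) | COC12CC(O)C(O)CC1(C)C2(Br)Br | intermediate
6 | 7,7-dibromo-1-methoxy-6-methylbicyclo[4.1.0]heptane-3,4-dione | COC12CC(=O)C(=O)CC1(C)C2(Br)Br | intermediate (not isolated)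
7 | 5-bromo-6-methoxy-4-methyltropolone | COc1cc(=O)c(O)cc(C)c1Br | intermediate
8 | 6-methoxy-4-methyltropolone | COc1cc(=O)c(O)cc(C)c1 | intermediate
9 | 6-hydroxy-4-methyltropolone (2,6-dihydroxy-4-methylcyclohepta-2,4,6-trien-1-one) | O=c1c(O)cc(C)cc(O)c1 | intermediate
10 | 5,6-(isopropylidenedioxy)-3-methyltropone | Cc1cc(=O)cc2OC(C)(C)Oc2c1 | intermediate
11 | crotonaldehyde | C/C=C/C=O | starting material
12 | dimethyl bromomalonate | COC(=O)C(Br)C(=O)OC | starting material
13 | dimethyl (2S,3S)-2-formyl-3-methylcyclopropane-1,1-dicarboxylate | COC(=O)C1(C(=O)OC)[C@@H](C)[C@@H]1C=O | intermediate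
14 | dimethyl (2S,3S)-2-methyl-3-vinylcyclopropane-1,1-dicarboxylate | COC(=O)C1(C(=O)OC)[C@@H](C)[C@@H]1C=C | intermediate
15 | allylpalladium malonate zwitterion from 14 (sigma-allyl form drawn, bisphosphine omitted) | COC(=O)[C-](C(=O)OC)[C@@H](C)/C=C/C[Pd+] | intermediate (not isolated)
16 | dimethyl (2S,3R,4aR)-2-ethenyl-7,8-(isopropylidenedioxy)-3,5-dimethyl-2,3-dihydrocyclohepta[b]pyran-4,4(4aH)-dicarboxylate | CC1=CC2=C(C=C3O[C@@H](C=C)[C@H](C)C(C(=O)OC)(C(=O)OC)[C@@H]13)OC(C)(C)O2 | intermediate
17 | dioxolotropylium tetrafluoroborate from 16 (2S,3R) | CC1=C2C(=[O+][C@@H](C=C)[C@H](C)C2(C(=O)OC)C(=O)OC)C=C2OC(C)(C)OC2=C1.F[B-](F)(F)F | intermediate (not isolated)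
18 | dimethyl (2S,3R)-2-ethenyl-8-hydroxy-3,5-dimethyl-7-oxo-2,3-dihydrocyclohepta[b]pyran-4,4(7H)-dicarboxylate | Cc1cc(=O)c(O)cc2c1C(C(=O)OC)(C(=O)OC)[C@@H](C)[C@H](C=C)O2 | intermediate
19 | methyl (2S,3R)-2-ethenyl-8-hydroxy-3,5-dimethyl-7-oxo-2,3,4,7-tetrahydrocyclohepta[b]pyran-4-carboxylate (C4 epimers) | Cc1cc(=O)c(O)cc2c1C(C(=O)OC)[C@@H](C)[C@H](C=C)O2 | intermediate
20 | methyl (2S,3R)-2-ethenyl-7-methoxy-3,5-dimethyl-8-oxo-2,3,4,8-tetrahydrocyclohepta[b]pyran-4-carboxylate (C4 epimers) | Cc1cc(OC)c(=O)cc2c1C(C(=O)OC)[C@@H](C)[C@H](C=C)O2 | intermediate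
21 | (2S,3R)-2-ethenyl-7-methoxy-3,5-dimethyl-8-oxo-2,3,4,8-tetrahydrocyclohepta[b]pyran-4-carboxylic acid (C4 epimers) | Cc1cc(OC)c(=O)cc2c1C(C(=O)O)[C@@H](C)[C@H](C=C)O2 | intermediate
22 | 2-thioxopyridin-1(2H)-yl ester of 21 | Cc1cc(OC)c(=O)cc2c1C(C(=O)On1ccccc1=S)[C@@H](C)[C@H](C=C)O2 | intermediate (not isolated)
23 | (2S,3R)-2-ethenyl-7-methoxy-3,5-dimethyl-3,4-dihydrocyclohepta[b]pyran-8(2H)-one | Cc1cc(OC)c(=O)cc2c1C[C@@H](C)[C@H](C=C)O2 | intermediate
24 | (2R,3R)-2-(1,2-dihydroxyethyl)-7-methoxy-3,5-dimethyl-3,4-dihydrocyclohepta[b]pyran-8(2H)-one (carbinol epimers) | Cc1cc(OC)c(=O)cc2c1C[C@@H](C)[C@H](C(O)CO)O2 | intermediate (not isolated)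
25 | (2R,3R)-7-methoxy-3,5-dimethyl-8-oxo-2,3,4,8-tetrahydrocyclohepta[b]pyran-2-carbaldehyde | Cc1cc(OC)c(=O)cc2c1C[C@@H](C)[C@H](C=O)O2 | intermediate
26 | (2R,3R)-2-[(E)-2-iodoethenyl]-7-methoxy-3,5-dimethyl-3,4-dihydrocyclohepta[b]pyran-8(2H)-one | Cc1cc(OC)c(=O)cc2c1C[C@@H](C)[C@H](/C=C/I)O2 | intermediate
27 | dimethyl 2-vinylcyclopropane-1,1-dicarboxylate (racemic) | COC(=O)C1(C(=O)OC)CC1C=C | starting material
28 | allylpalladium malonate zwitterion from 27 (sigma-allyl form drawn, bisphosphine omitted) | COC(=O)[C-](C(=O)OC)C/C=C/C[Pd+] | intermediate (not isolated)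
29 | dimethyl (2R,4aR)-2-ethenyl-7,8-(isopropylidenedioxy)-5-methyl-2,3-dihydrocyclohepta[b]pyran-4,4(4aH)-dicarboxylate | CC1=CC2=C(C=C3O[C@@H](C=C)CC(C(=O)OC)(C(=O)OC)[C@@H]13)OC(C)(C)O2 | intermediate
30 | dioxolotropylium tetrafluoroborate from 29 (2R) | CC1=C2C(=[O+][C@@H](C=C)CC2(C(=O)OC)C(=O)OC)C=C2OC(C)(C)OC2=C1.F[B-](F)(F)F | intermediate (not isolated)
31 | dimethyl (2R)-2-ethenyl-8-hydroxy-5-methyl-7-oxo-2,3-dihydrocyclohepta[b]pyran-4,4(7H)-dicarboxylate | Cc1cc(=O)c(O)cc2c1C(C(=O)OC)(C(=O)OC)C[C@H](C=C)O2 | intermediate
32 | methyl (2R)-2-ethenyl-8-hydroxy-5-methyl-7-oxo-2,3,4,7-tetrahydrocyclohepta[b]pyran-4-carboxylate (C4 epimers) | Cc1cc(=O)c(O)cc2c1C(C(=O)OC)C[C@H](C=C)O2 | intermediate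
33 | methyl (2R)-2-ethenyl-7-methoxy-5-methyl-8-oxo-2,3,4,8-tetrahydrocyclohepta[b]pyran-4-carboxylate (C4 epimers) | Cc1cc(OC)c(=O)cc2c1C(C(=O)OC)C[C@H](C=C)O2 | intermediate
34 | (2R)-2-ethenyl-7-methoxy-5-methyl-8-oxo-2,3,4,8-tetrahydrocyclohepta[b]pyran-4-carboxylic acid (C4 epimers) | Cc1cc(OC)c(=O)cc2c1C(C(=O)O)C[C@H](C=C)O2 | intermediate
35 | 2-thioxopyridin-1(2H)-yl ester of 34 | Cc1cc(OC)c(=O)cc2c1C(C(=O)On1ccccc1=S)C[C@H](C=C)O2 | intermediate (not isolated)
36 | (2R)-2-ethenyl-7-methoxy-5-methyl-3,4-dihydrocyclohepta[b]pyran-8(2H)-one | Cc1cc(OC)c(=O)cc2c1CC[C@H](C=C)O2 | intermediate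
37 | (2R)-7-methoxy-5-methyl-2-[(E)-2-(4,4,5,5-tetramethyl-1,3,2-dioxaborolan-2-yl)ethenyl]-3,4-dihydrocyclohepta[b]pyran-8(2H)-one | Cc1cc(OC)c(=O)cc2c1CC[C@H](/C=C/B1OC(C)(C)C(C)(C)O1)O2 | intermediate
38 | (2R,3R)-7-methoxy-2-{(1E,3E)-4-[(2R)-7-methoxy-5-methyl-8-oxo-2,3,4,8-tetrahydrocyclohepta[b]pyran-2-yl]buta-1,3-dien-1-yl}-3,5-dimethyl-3,4-dihydrocyclohepta[b]pyran-8(2H)-one | Cc1cc(OC)c(=O)cc2c1C[C@@H](C)[C@H](/C=C/C=C/[C@H]1CCc3c(C)cc(OC)c(=O)cc3O1)O2 | intermediate
39 | (2R,3R)-8-hydroxy-2-{(1E,3E)-4-[(2R)-8-hydroxy-5-methyl-7-oxo-2,3,4,7-tetrahydrocyclohepta[b]pyran-2-yl]buta-1,3-dien-1-yl}-3,5-dimethyl-3,4-dihydrocyclohepta[b]pyran-7(2H)-one (CNP0332980.1) | Cc1cc(=O)c(O)cc2c1C[C@@H](C)[C@H](/C=C/C=C/[C@H]1CCc3c(C)cc(=O)c(O)cc3O1)O2 | target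

## Step count and least certain steps

Total: 26 steps. Longest linear sequence: 17 steps (steps 1–7, 10–17, 25 and 26). The branch through the second half (steps 1–7, 18–24, 25 and 26) has 16.

**Step 10 (key step).** Three things can go wrong. The malonate terminus of 15 may add to C9 instead of C4a, which is the more hindered site. The trienolate may close through carbon (C9) and not through oxygen, which would give a bridged ketone. The oxygen may attack the other allyl face, which would erode the trans C2/C3 relationship. The fallback uses the known Lewis-acid [8+3] cycloaddition of tropones with donor–acceptor cyclopropanes. From 10 and 14 with Sc(OTf)3 in CH2Cl2 the tropone oxygen opens the activated cyclopropane at the vinyl-bearing carbon first, so the O1–C2 bond exists before any carbon closure can compete, and the malonate then closes onto C4a. An invertive opening would give the C2-epimeric cycloadduct F1, although a vinyl donor may ionise loosely enough to give 16 directly. F1 is taken through the conditions of step 11 to the cis tropolone diester F2. The allylic C2–O1 bond of F2, a vinylogous carboxylate leaving group, is then ionised reversibly with Pd(PPh3)4 in THF (Tsuji–Trost equilibration) and should settle at the trans isomer 18, where the route is rejoined.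

**Step 18.** The ligand may discriminate the two allyl faces poorly, or a reversible ring closure may erode the enantiomeric purity; the regiochemical questions of step 10 apply as well. The fallback is again the known Lewis-acid annulation, now without stereocontrol: 10 and 27 with Sc(OTf)3 give the racemic cycloadduct F3, the conditions of step 19 give the racemic tropolone diester F4, and F4 is resolved by preparative chromatography on a chiral stationary phase. The (2R)-enantiomer is 31, where the route is rejoined.

**Step 11.** Hydride transfer from C4a may be slow, because that C–H bond is flanked by the quaternary C4 and the C5 methyl group, and the trityl cation could then attack the enol ethers instead. Hydrolysis could also open the pyran if water reaches C9a of the cation. The fallback changes the order: from 16, the conditions of step 12 remove one ester first and give the monoester F5, in which C4a is less shielded. Hydrogen shifts at that temperature may move the triene, but every isomer leads to the same cation. Hydride abstraction and buffered hydrolysis then give 19 directly.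

**Step 7.** Ketal exchange on an ene-diol of this kind is an unfavourable equilibrium, as it is for catechols, and may stop at open mixed ketals. The fallback replaces the equilibrium by an irreversible double substitution: 9 and dichlorodiphenylmethane at 160 °C, with loss of HCl, give the diphenylmethylene ketal F6. F6 takes the place of 10 in steps 10 and 18 and gives the cycloadducts F7 and F8. Under the conditions of steps 11 and 19 these lose benzophenone in place of acetone and return to 18 and 31.

**Step 25.** Zerovalent palladium may ionise the allylic ether bonds of 37 or 38, which would scramble C2′ (and C2) or open a pyran; protodeboronation of 37 is a lesser risk. The fallback is free of palladium. From 36, the conditions of step 16 give the aldehyde F9. A Takai-type olefination with Bu3SnCHBr2, CrCl2 and LiI gives the (E)-alkenylstannane F10. Coupling of F10 with 26, mediated by copper thiophene-2-carboxylate (CuTC, C5H3CuO2S, monovalent copper) in NMP at 0 °C, gives 38.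

## Further compounds

F1 | step 10 | dimethyl (2R,3R,4aR)-2-ethenyl-7,8-(isopropylidenedioxy)-3,5-dimethyl-2,3-dihydrocyclohepta[b]pyran-4,4(4aH)-dicarboxylate | CC1=CC2=C(C=C3O[C@H](C=C)[C@H](C)C(C(=O)OC)(C(=O)OC)[C@@H]13)OC(C)(C)O2
F2 | step 10 | dimethyl (2R,3R)-2-ethenyl-8-hydroxy-3,5-dimethyl-7-oxo-2,3-dihydrocyclohepta[b]pyran-4,4(7H)-dicarboxylate | Cc1cc(=O)c(O)cc2c1C(C(=O)OC)(C(=O)OC)[C@@H](C)[C@@H](C=C)O2
F3 | step 18 | racemic dimethyl 2-ethenyl-7,8-(isopropylidenedioxy)-5-methyl-2,3-dihydrocyclohepta[b]pyran-4,4(4aH)-dicarboxylate | CC1=CC2=C(C=C3OC(C=C)CC(C(=O)OC)(C(=O)OC)C13)OC(C)(C)O2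
F4 | step 18 | racemic dimethyl 2-ethenyl-8-hydroxy-5-methyl-7-oxo-2,3-dihydrocyclohepta[b]pyran-4,4(7H)-dicarboxylate | Cc1cc(=O)c(O)cc2c1C(C(=O)OC)(C(=O)OC)CC(C=C)O2
F5 | step 11 | methyl (2S,3R)-2-ethenyl-7,8-(isopropylidenedioxy)-3,5-dimethyl-2,3,4,4a-tetrahydrocyclohepta[b]pyran-4-carboxylate (C4 and C4a epimers) | CC1=CC2=C(C=C3O[C@@H](C=C)[C@H](C)C(C(=O)OC)C13)OC(C)(C)O2
F6 | step 7 | 5,6-(diphenylmethylenedioxy)-3-methyltropone | Cc1cc(=O)cc2OC(c3ccccc3)(c3ccccc3)Oc2c1
F7 | step 7 | dimethyl (2S,3R,4aR)-2-ethenyl-7,8-(diphenylmethylenedioxy)-3,5-dimethyl-2,3-dihydrocyclohepta[b]pyran-4,4(4aH)-dicarboxylate | CC1=CC2=C(C=C3O[C@@H](C=C)[C@H](C)C(C(=O)OC)(C(=O)OC)[C@@H]13)OC(c1ccccc1)(c1ccccc1)O2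
F8 | step 7 | dimethyl (2R,4aR)-2-ethenyl-7,8-(diphenylmethylenedioxy)-5-methyl-2,3-dihydrocyclohepta[b]pyran-4,4(4aH)-dicarboxylate | CC1=CC2=C(C=C3O[C@@H](C=C)CC(C(=O)OC)(C(=O)OC)[C@@H]13)OC(c1ccccc1)(c1ccccc1)O2
F9 | step 25 | (2R)-7-methoxy-5-methyl-8-oxo-2,3,4,8-tetrahydrocyclohepta[b]pyran-2-carbaldehyde | Cc1cc(OC)c(=O)cc2c1CC[C@H](C=O)O2
F10 | step 25 | (2R)-7-methoxy-5-methyl-2-[(E)-2-(tributylstannyl)ethenyl]-3,4-dihydrocyclohepta[b]pyran-8(2H)-one | Cc1cc(OC)c(=O)cc2c1CC[C@H](/C=C/[Sn](CCCC)(CCCC)CCCC)O2
A1 | alternative 1 | 5-bromo-6-methoxy-4-methyltropolone | COc1cc(=O)c(O)cc(C)c1Br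
A2 | alternative 2 | pyran-fused 8-oxabicyclo[3.2.1]octadienone with a silyloxymethyl group on C2 | C1[C@@H](C)[C@H](CO[Si](C)(C)C(C)(C)C)OC2=C[C@@H]3O[C@]12C(C)=CC3=O
A3 | alternative 3 | bis(O-methyl) ether of the target | Cc1cc(OC)c(=O)cc2c1C[C@@H](C)[C@H](/C=C/C=C/[C@H]1CCc3c(C)cc(OC)c(=O)cc3O1)O2
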